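The oxolane is cut across O1–C2 and C3–C4 into two aryl-C3 halves: enantiopure (S)-1-(3,4-dimethoxyphenyl)allyl alcohol (O1, C5, C4 and the future C4 methyl) and the acetate of (E)-4-propenylsyringol (C2, C3 and its methyl). In one flask, iodoetherification places O1 on benzylic C2 and a tin hydride 5-exo radical cyclization of the derived C3 radical onto the allyl group makes C3–C4, turning the alkene terminus into the C4 methyl. The step exploits the cation-stabilising benzylic carbon C2 beside the syringyl ring and the 3-oxahex-5-enyl array C3–C2–O1–C5–C4=CH2 latent in the oxolane; C5 relays its configuration to C4 and C3, and C2 is finally equilibrated through a quinone methide.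

Key step: step 4

Remark: oxolane atoms are numbered O1, C2 (bearing the 4-hydroxy-3,5-dimethoxyphenyl ring), C3, C4, C5 (bearing the 3,4-dimethoxyphenyl ring). The two C2 epimers formed in step 4 are carried on together and converge in step 5; the alkene geometry of 5 is lost in step 4, so any Z isomer in commercial material is equally usable.

Step 1
Reactants: 1 3,4-dimethoxybenzaldehyde; 2 vinylmagnesium bromide
Product: 3 racemic 1-(3,4-dimethoxyphenyl)prop-2-en-1-ol
Conditions: CH2=CHMgBr, THF, 0 °C; aqueous work-up
Reagents that add atoms: vinylmagnesium bromide, C=C[Mg]Br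
Why: Grignard 1,2-addition to the aldehyde should give the secondary allylic alcohol as the racemate, no stereocontrol being needed at this stage.

Step 2
Reactants: 3 racemic 1-(3,4-dimethoxyphenyl)prop-2-en-1-ol
Product: 4 (1S)-1-(3,4-dimethoxyphenyl)prop-2-en-1-ol
Conditions: Novozym 435 (immobilised Candida antarctica lipase B), vinyl acetate, MTBE, 30 °C, stopped just past half conversion; chromatography
Reagents that add atoms: none
Why: Lipase-catalysed kinetic resolution by enantioselective transesterification should acylate the (R)-alcohol (aryl in the large pocket, vinyl in the medium pocket) and leave the (S)-alcohol, which becomes C5 of the target, unreacted.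

Step 3
Reactants: 5 2,6-dimethoxy-4-[(1E)-prop-1-en-1-yl]phenol
Product: 6 2,6-dimethoxy-4-[(1E)-prop-1-en-1-yl]phenyl acetate
Conditions: Ac2O, pyridine, rt
Reagents that add atoms: acetic anhydride, CC(=O)OC(C)=O
Why: O-acylation with an anhydride masks the phenol so that NIS in step 4 attacks only the alkene and no quinone methide forms prematurely.

Step 4
Reactants: 4 (1S)-1-(3,4-dimethoxyphenyl)prop-2-en-1-ol; 6 2,6-dimethoxy-4-[(1E)-prop-1-en-1-yl]phenyl acetate
Product: 8 4-[(2RS,3R,4S,5S)-5-(3,4-dimethoxyphenyl)-3,4-dimethyloxolan-2-yl]-2,6-dimethoxyphenyl acetate (both C2 epimers), via β-iodo ether 7 (not isolated)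
Conditions: NIS, 4 Å molecular sieves, CH2Cl2, −20 to 0 °C, dark (6 and NIS in excess); then Bu3SnH, Et3B (cat.), air, toluene, −40 to 0 °C
Reagents that add atoms: none
Why: NIS forms an iodonium ion on the conjugated propenyl alkene of 6 and alcohol 4 opens it anti at the benzylic carbon (iodoetherification), which makes O1–C2 and leaves a C3–I bond; Bu3SnH with Et3B/air then abstracts iodine, the C3 radical closes onto the internal carbon of the allyl group to make C3–C4, and the exocyclic primary radical takes hydrogen from tin to become the C4 methyl. The closest known reaction type is alkene cohalogenation followed by Ueno–Stork-type reductive radical cyclization of a β-halo allyl ether, telescoped here because the β-iodo benzylic ether is too labile to isolate. The oxolane ring closes by 5-exo-trig radical attack of a 3-oxahex-5-enyl radical, a closure expected to outrun direct reduction by tin hydride. C4 is controlled by the existing C5 centre, whose aryl group sits pseudo-equatorial in the chair-like transition state (4,5-trans), and C3 by the preference of the methyl on the radical carbon to end cis to the new C4 methyl and trans to the C2 aryl; C2 arises in an intermolecular capture without control and is corrected in step 5. The step needs regioselective opening at C2, secured by the aryl ring that stabilises positive charge there, and chemoselective iodination of the propenyl alkene over the isolated allyl alkene of 4, secured by the higher nucleophilicity of the styrene-type double bond.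

Step 5
Reactants: 8 4-[(2RS,3R,4S,5S)-5-(3,4-dimethoxyphenyl)-3,4-dimethyloxolan-2-yl]-2,6-dimethoxyphenyl acetate
Product: 10 4-[(2R,3R,4S,5S)-5-(3,4-dimethoxyphenyl)-3,4-dimethyloxolan-2-yl]-2,6-dimethoxyphenol, via phenol epimer mixture 9 (not isolated)
Conditions: K2CO3 (cat.), MeOH, 0 °C to rt; solvent exchange; then CSA (cat.), CH2Cl2, 0 °C to rt
Reagents that add atoms: none
Why: Methanolysis of the aryl acetate (transesterification) frees the para-hydroxyl, which lets catalytic acid open and re-close the C2–O1 bond through the para-quinone methide (reversible oxa-1,6-addition), so that both C2 epimers should converge under thermodynamic control on the 2,3-trans, 2,5-cis arrangement while C5, whose aryl ring has no para-hydroxyl, should not ionise under these mild conditions.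

Compound list
1 | 3,4-dimethoxybenzaldehyde | COc1ccc(C=O)cc1OC | starting material
2 | vinylmagnesium bromide | C=C[Mg]Br | starting material
3 | racemic 1-(3,4-dimethoxyphenyl)prop-2-en-1-ol | COc1ccc(C(O)C=C)cc1OC | intermediate
4 | (1S)-1-(3,4-dimethoxyphenyl)prop-2-en-1-ol | COc1ccc([C@H](C=C)O)cc1OC | intermediate
5 | 2,6-dimethoxy-4-[(1E)-prop-1-en-1-yl]phenol | C/C=C/c1cc(OC)c(O)c(OC)c1 | starting material
6 | 2,6-dimethoxy-4-[(1E)-prop-1-en-1-yl]phenyl acetate | C/C=C/c1cc(OC)c(OC(C)=O)c(OC)c1 | intermediate
7 | 4-(1-{[(1S)-1-(3,4-dimethoxyphenyl)prop-2-en-1-yl]oxy}-2-iodopropyl)-2,6-dimethoxyphenyl acetate (anti adducts, both epimers at the ether carbon of the propyl chain) | COc1ccc([C@H](C=C)OC(C(C)I)c2cc(OC)c(OC(C)=O)c(OC)c2)cc1OC | intermediate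
8 | 4-[(2RS,3R,4S,5S)-5-(3,4-dimethoxyphenyl)-3,4-dimethyloxolan-2-yl]-2,6-dimethoxyphenyl acetate (C2 epimers) | COc1ccc([C@H]2OC(c3cc(OC)c(OC(C)=O)c(OC)c3)[C@H](C)[C@@H]2C)cc1OC | intermediate
9 | 4-[(2RS,3R,4S,5S)-5-(3,4-dimethoxyphenyl)-3,4-dimethyloxolan-2-yl]-2,6-dimethoxyphenol (C2 epimers) | COc1ccc([C@H]2OC(c3cc(OC)c(O)c(OC)c3)[C@H](C)[C@@H]2C)cc1OC | intermediate
10 | 4-[(2R,3R,4S,5S)-5-(3,4-dimethoxyphenyl)-3,4-dimethyloxolan-2-yl]-2,6-dimethoxyphenol | COc1ccc([C@H]2O[C@@H](c3cc(OC)c(O)c(OC)c3)[C@H](C)[C@@H]2C)cc1OC | target

Total step count: 5. Longest linear sequence: 4 steps (steps 1, 2, 4, 5).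

Steps most likely to fail

Step 4. The iodonium ion may be captured too slowly by a single equivalent of a hindered secondary alcohol, so that succinimide or iodide adds instead. The C2 epimer whose aryl group cannot sit pseudo-equatorial may also cyclize with poor facial control at C3. The fallback sets out from 6 (with 4 as the second component) and comes back at 8. Epoxidation of 6 with mCPBA/NaHCO3 should give racemic trans-4-(3-methyloxiran-2-yl)-2,6-dimethoxyphenyl acetate F1. Alcoholysis of F1 by 4 at the benzylic carbon, catalysed by Bi(OTf)3 in CH2Cl2 at low temperature, should give the stable 4-(1-{[(1S)-1-(3,4-dimethoxyphenyl)prop-2-en-1-yl]oxy}-2-hydroxypropyl)-2,6-dimethoxyphenyl acetate F2, which can be purified and, if wished, separated into its epimers at the ether carbon. 1,1'-Thiocarbonyldiimidazole then converts the secondary alcohol into the O-alkyl imidazole-1-carbothioate F3. Bu3SnH/AIBN in toluene at 80 °C (Barton–McCombie-type C–O homolysis) generates the same C3 radical, whose 5-exo cyclization returns to 8.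

Step 5. The acid may also ionise the C5–O1 bond next to the 3,4-dimethoxyphenyl ring, which would scramble C5, or the quinone methide may be intercepted intermolecularly or tautomerise to a styrene. The fallback sets out from 8 and comes back at 10. The C2 epimers of 8 are separated by chromatography into the (2R)-acetate F4 and the (2S)-acetate F5. Methanolysis of F4 alone (K2CO3, MeOH) gives 10 without any acid exposure. F5 is deacetylated in the same way to the (2S)-phenol F6, which is isomerised with DBU in toluene at 80 °C through its phenolate (retro-oxa-1,6-addition to the quinone methide and re-addition), a pathway that cannot affect C5, to give more 10.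

Step 2. The enzyme may discriminate poorly between the enantiomers of this aryl vinyl carbinol, and half of the material is lost in any case. The fallback sets out from 1 and comes back at 4. Catalytic asymmetric vinylation of 1 with (CH2=CH)2Zn, made from CH2=CHMgBr and ZnCl2, in the presence of a chiral β-amino alcohol ligand such as (−)-3-exo-(dimethylamino)isoborneol, the ligand antipode being chosen to deliver the (S)-alcohol, should give 4 directly; no new compound is made.

Further compounds
F1 | step 4 | racemic trans-4-(3-methyloxiran-2-yl)-2,6-dimethoxyphenyl acetate (one enantiomer drawn) | C[C@H]1O[C@@H]1c2cc(OC)c(OC(C)=O)c(OC)c2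
F2 | step 4 | 4-(1-{[(1S)-1-(3,4-dimethoxyphenyl)prop-2-en-1-yl]oxy}-2-hydroxypropyl)-2,6-dimethoxyphenyl acetate (both epimers at the ether carbon) | COc1ccc([C@H](C=C)OC(C(C)O)c2cc(OC)c(OC(C)=O)c(OC)c2)cc1OC
F3 | step 4 | O-[1-(4-acetoxy-3,5-dimethoxyphenyl)-1-{[(1S)-1-(3,4-dimethoxyphenyl)prop-2-en-1-yl]oxy}propan-2-yl] 1H-imidazole-1-carbothioate | COc1ccc([C@H](C=C)OC(C(C)OC(=S)n2ccnc2)c3cc(OC)c(OC(C)=O)c(OC)c3)cc1OC
F4 | step 5 | 4-[(2R,3R,4S,5S)-5-(3,4-dimethoxyphenyl)-3,4-dimethyloxolan-2-yl]-2,6-dimethoxyphenyl acetate | COc1ccc([C@H]2O[C@@H](c3cc(OC)c(OC(C)=O)c(OC)c3)[C@H](C)[C@@H]2C)cc1OC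
F5 | step 5 | 4-[(2S,3R,4S,5S)-5-(3,4-dimethoxyphenyl)-3,4-dimethyloxolan-2-yl]-2,6-dimethoxyphenyl acetate | COc1ccc([C@H]2O[C@H](c3cc(OC)c(OC(C)=O)c(OC)c3)[C@H](C)[C@@H]2C)cc1OC
F6 | step 5 | 4-[(2S,3R,4S,5S)-5-(3,4-dimethoxyphenyl)-3,4-dimethyloxolan-2-yl]-2,6-dimethoxyphenol | COc1ccc([C@H]2O[C@H](c3cc(OC)c(O)c(OC)c3)[C@H](C)[C@@H]2C)cc1OC
F0 | step 2 | none | none
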